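**Plan**
1. Starting materials: (R)-Hajos–Parrish ketone 1, umbelliferone 2 and angelic acid 3.
2. Retrosynthetic cuts, in order: the C3 O–acyl bond (to 3), the C11–O aryl ether bond (to 2), the C9–C11 bond (back to a C9 ketone), then the C7–C8 bond of ring B.
3. Enabling feature: in ring B the carbinol carbon C8 (OH and CH3) is bonded to C9. With C9 as a ketone, the unit C7–C8(OH)(CH3)–C9(=O)–C10 is the 1,2-shift isomer of a 1-acetylcyclopentanol, so ring B can be grown out of the five-membered ring C5–C6–C7–C9–C10.
4. Forward order: ring A and the five-membered ring come fused in 1. Ring A is finished first (C4 gem-dimethyl, C3–O, H-5). C8 and C12 are then added at C9 and raised to the acetyl carbinol, the ketol shift turns the five-membered ring into ring B, C11 is added, and coumarin and angelate go on last.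
5. Stereochemistry: C10 comes from 1. C3, C5 and the C9 carbinol are set by attack anti to the axial methyl groups. C8 is set by chirality transfer from C9 inside an aluminium chelate, and C9–H by hydroboration anti to the C8 and C10 methyl groups. The Z alkene arrives unchanged with 3.

Key step: step 10

Remark: drimane numbering is used for every intermediate (C8 and C12 are the two carbons added at C9, C11 is the carbon added last). "Methyl face" is the face carrying the C10 methyl group and "open face" is the opposite one. The R enantiomer of 1 is taken as commercially available.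

**Step 1**
Reactants: 1 (R)-Hajos–Parrish ketone
Product: 4 C9 ethylene ketal of 1 (C3 enone intact; 10R)
Conditions: (TMSOCH2)2, TMSOTf (cat.), CH2Cl2, −78 → −20 °C; pyridine quench
Reagents that add atoms: 1,2-bis(trimethylsilyloxy)ethane C[Si](C)(C)OCCO[Si](C)(C)C
Why: Noyori ketalisation under kinetic control should mask only the isolated cyclopentanone C9, which is more electrophilic than the conjugated C3 carbonyl, and the low temperature keeps the C4=C5 double bond in place.

**Step 2**
Reactants: 4 C9 ethylene ketal of 1
Product: 6 4,4-dimethyl-5(6)-en-3-one C9 ketal, via 4-methyl enone 5 (not isolated)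
Conditions: KOtBu (3 equiv), tBuOH/THF, rt; MeI (excess), 0 °C → rt
Reagents that add atoms: iodomethane CI
Why: Deconjugative α,α-dialkylation of the extended enolate, the classical 4,4-dimethylation of Δ4-3-keto steroids and of the Wieland–Miescher ketal, should place both methyl groups on C4 and leave the alkene at C5=C6, while the ketal keeps C7 from being enolised.

**Step 3**
Reactants: 6 4,4-dimethyl-5(6)-en-3-one C9 ketal
Product: 7 (3R)-3-hydroxy-4,4-dimethyl-5(6)-ene C9 ketal (OH equatorial on the methyl face)
Conditions: NaBH4, MeOH, 0 °C → rt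
Reagents that add atoms: none
Why: In this borohydride reduction of a 4,4-dimethyl-3-ketone the hydride should come along the axial path from the open face, away from the axial C4 and C10 methyl groups, which sets C3 with an equatorial hydroxyl as in 4,4-dimethyl-3-oxo steroids and triterpenes.

**Step 4**
Reactants: 7 (3R)-3-hydroxy-4,4-dimethyl-5(6)-ene C9 ketal
Product: 8 3-O-TBS ether of 7
Conditions: TBSCl, imidazole, DMAP (cat.), DMF, 60 °C
Reagents that add atoms: tert-butyldimethylsilyl chloride CC(C)(C)[Si](C)(C)Cl
Why: Standard silylation of a hindered secondary alcohol gives an ether that should survive ylide, OsO4, aluminium alkoxide, titanium carbene and borane, and that leaves with fluoride at the end.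

**Step 5**
Reactants: 8 3-O-TBS ether of 7
Product: 9 trans-hydrindane C9 ketal (H-5 on the open face; anti to the C10 methyl)
Conditions: H2 (50 bar), 10% Pd/C, EtOAc, 50 °C
Reagents that add atoms: none
Why: In heterogeneous syn hydrogenation only the open face of C5=C6 can reach the metal, because the axial C4 and C10 methyl groups cover the other face, so H-5 should enter anti to the C10 methyl and give the trans fusion, as for 4,4-dimethyl-Δ5 steroids.

**Step 6**
Reactants: 9 trans-hydrindane C9 ketal
Product: 10 3-TBSO-4,4,10-trimethyl-trans-hydrindan-9-one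
Conditions: PPTS, acetone/H2O, reflux
Reagents that add atoms: water O
Why: Mild acid hydrolysis of the ketal follows the practice for steroid 17-ketals; the hindered TBS ether should hold, and C5 is not α to the new ketone, so the ring fusion cannot epimerise.

**Step 7**
Reactants: 10 3-TBSO-4,4,10-trimethyl-trans-hydrindan-9-one
Product: 11 (Z)-9(8)-ethylidene hydrindane (C12 methyl cis to C10)
Conditions: EtPPh3Br, KOtBu, THF, reflux
Reagents that add atoms: ethyltriphenylphosphonium bromide [Br-].CC[P+](c1ccccc1)(c1ccccc1)c1ccccc1
Why: Wittig ethylidenation with the non-stabilised ylide is routine for the equally hindered 17-oxo steroids and should give mainly the Z alkene, whose geometry does not matter later because C8 becomes a carbonyl carbon.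

**Step 8**
Reactants: 11 (Z)-9(8)-ethylidene hydrindane
Product: 12 8,9-diol (9-OH on the open face; side chain on the methyl face; 8R)
Conditions: OsO4 (5 mol %), NMO, MeSO2NH2, acetone/tBuOH/H2O, rt
Reagents that add atoms: N-methylmorpholine N-oxide C[N+]1([O-])CCOCC1; water O; both oxygens are passed on by osmium tetroxide O=[Os](=O)(=O)=O, which is regenerated
Why: In this Upjohn dihydroxylation OsO4 should add syn to the open face, anti to the C10 methyl next to C9, as with steroid 17(20)-enes, which puts the C9 hydroxyl on the open face and the two-carbon chain on the methyl face.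

**Step 9**
Reactants: 12 8,9-diol
Product: 13 C9 acetyl carbinol (9-OH on the open face; acetyl on the methyl face)
Conditions: IBX, DMSO/THF, rt
Reagents that add atoms: none
Why: IBX oxidises the secondary alcohol of a 1,2-diol to the α-ketol without glycol cleavage and under neutral conditions, so no early ketol shift should occur, and the tertiary C9 carbinol cannot be oxidised.

**Step 10**
Reactants: 13 C9 acetyl carbinol
Product: 16 ent-3β-(tert-butyldimethylsilyloxy)-8α-hydroxy-11-nordriman-9-one (8-CH3 axial on the methyl face; 8-OH equatorial on the open face), via aluminium chelate 14 (not isolated), via rearranged aluminium alkoxide 15 (not isolated)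
Conditions: Al(OtBu)3 (1.5 equiv), toluene, 100 °C, short contact; aq. potassium sodium tartrate
Reagents that add atoms: aluminium tri-tert-butoxide CC(C)(C)O[Al](OC(C)(C)C)OC(C)(C)C (its atoms stay only in 14 and 15; none remain in 16)
Why: Al(OtBu)3 exchanges one alkoxide for the C9 carbinol and also binds the acetyl oxygen, so chelate 14 holds the two C–O bonds syn; the C9–C7 σ bond, which overlaps with the acetyl π* orbital, then moves suprafacially to the carbonyl carbon C8 as C9–O turns into the ketone, and work-up frees 16 from alkoxide 15. The closest known reaction type is the Lewis-acid α-ketol (acyloin) rearrangement, specifically the D-homoannulation of 17α-hydroxy-20-oxo steroids, whose ring D with its angular methyl group is the same substructure. Ring B is not closed by an exo or endo cyclisation but by a one-carbon enlargement: C8 is inserted between C9 and C7 of the ring C5–C6–C7–C9–C10, forming C7–C8 and breaking C7–C9. The only new stereocentre, C8, is set by transfer of chirality from C9, which is lost: with the carbonyl oxygen held beside the open-face C9 oxygen, C7 can reach only the carbonyl face that leaves O8 equatorial on the open face and the methyl group axial on the methyl face. The step needs migration of C7 rather than C10, and the C9 configuration secures this, because an acetyl group on the methyl face lets C8 slip between C9 and C7 into a chair-shaped ring B, whereas insertion between C9 and C10 would pass through a boat and join two fully substituted carbons. Relief of trans-hydrindane strain drives the shift, and a short reaction time in an aprotic medium should keep the kinetic C8 configuration from equilibrating.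

**Step 11**
Reactants: 16 ent-3β-(tert-butyldimethylsilyloxy)-8α-hydroxy-11-nordriman-9-one
Product: 17 8-O-TES ether of 16
Conditions: TESOTf, 2,6-lutidine, CH2Cl2, −78 → 0 °C
Reagents that add atoms: triethylsilyl triflate CC[Si](CC)(CC)OS(=O)(=O)C(F)(F)F
Why: Silyl triflate silylation of the tertiary alcohol removes the proton that any further ketol shift would need, which locks C8, and keeps the hydroxyl from consuming the titanium reagent.

**Step 12**
Reactants: 17 8-O-TES ether of 16
Product: 18 ent-3β-TBSO-8α-TESO-drim-9(11)-ene
Conditions: Cp2TiMe2 (4 equiv), toluene, 80 °C, dark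
Reagents that add atoms: dimethyltitanocene C[Ti+2]C.c1cc[cH-]c1.c1cc[cH-]c1
Why: Petasis olefination delivers a non-basic, compact titanium methylidene suited to hindered ketones on which phosphorus ylides are sluggish, and 17 has no α-hydrogen, so enolisation cannot compete.

**Step 13**
Reactants: 18 ent-3β-TBSO-8α-TESO-drim-9(11)-ene
Product: 20 ent-3β-TBSO-8α-TESO-driman-11-ol (H-9 on the open face; CH2OH equatorial on the methyl face), via primary alkylborane 19 (not isolated)
Conditions: BH3·THF, THF, 0 °C → rt; then NaOH, H2O2, 0 °C → rt
Reagents that add atoms: borane–THF B.C1CCOC1 (boron only in 19); hydrogen peroxide OO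
Why: In anti-Markovnikov hydroboration–oxidation boron goes to C11 and hydrogen to C9 from the open face, since the axial methyl groups on C8 and C10 flank C9 and block the other face, which sets C9 as expected for drim-9(11)-en-8-ol derivatives.

**Step 14**
Reactants: 20 ent-3β-TBSO-8α-TESO-driman-11-ol; 2 umbelliferone
Product: 21 7-[(ent-3β-TBSO-8α-TESO-driman-11-yl)oxy]coumarin
Conditions: PPh3, DIAD, THF, 0 → 50 °C
Reagents that add atoms: none
Why: Mitsunobu etherification of a primary alcohol with an acidic phenol forms the C11–O bond by SN2 at a carbon that is no stereocentre, and the silyl group on O8 rules out ring closure onto C11.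

**Step 15**
Reactants: 21 7-[(ent-3β-TBSO-8α-TESO-driman-11-yl)oxy]coumarin
Product: 22 7-[(ent-3β,8α-dihydroxydriman-11-yl)oxy]coumarin
Conditions: aq. HF (48 %), MeCN/CH2Cl2, rt
Reagents that add atoms: none
Why: Fluoride-driven cleavage removes both silyl ethers in one operation under conditions that should spare the coumarin lactone, the aryl ether and the tertiary alcohol.

**Step 16**
Reactants: 22 7-[(ent-3β,8α-dihydroxydriman-11-yl)oxy]coumarin; 3 angelic acid
Product: 24 target CNP0189964.2 (3R,5S,8S,9R,10R; Z angelate at O3), via mixed anhydride 23 (not isolated)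
Conditions: 3, 2,4,6-Cl3C6H2COCl, Et3N, toluene, rt; then 22, 80 °C
Reagents that add atoms: 2,4,6-trichlorobenzoyl chloride O=C(Cl)c1c(Cl)cc(Cl)cc1Cl (its atoms stay only in 23)
Why: Yamaguchi-type mixed-anhydride esterification without a nucleophilic catalyst is the protocol of choice for angelates because it avoids Z to E isomerisation, and only the secondary C3 hydroxyl should react, the tertiary C8 hydroxyl being far less reactive.

**Compound list**
1 | (R)-Hajos–Parrish ketone, (7aR)-7a-methyl-2,3,7,7a-tetrahydro-1H-indene-1,5(6H)-dione | O=C1CC[C@]2(C)C(CCC2=O)=C1 | starting material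
2 | umbelliferone (7-hydroxycoumarin) | Oc1ccc2ccc(=O)oc2c1 | starting material
3 | angelic acid, (Z)-2-methylbut-2-enoic acid | C/C=C(/C)C(=O)O | starting material
4 | C9 ethylene ketal of 1, C3 enone intact | O=C1CC[C@]2(C)C(CCC23OCCO3)=C1 | intermediate
5 | 4-methyl enone, C9 ketal (not isolated) | O=C1CC[C@]2(C)C(CCC23OCCO3)=C1C | intermediate
6 | 4,4-dimethyl-5(6)-en-3-one, C9 ketal | O=C1CC[C@]2(C)C(=CCC23OCCO3)C1(C)C | intermediate
7 | (3R)-3-hydroxy-4,4-dimethyl-5(6)-ene, C9 ketal, OH equatorial on the methyl face | O[C@@H]1CC[C@]2(C)C(=CCC23OCCO3)C1(C)C | intermediate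
8 | 3-O-TBS ether of 7 | CC(C)(C)[Si](C)(C)O[C@@H]1CC[C@]2(C)C(=CCC23OCCO3)C1(C)C | intermediate
9 | trans-hydrindane C9 ketal, H-5 on the open face | CC(C)(C)[Si](C)(C)O[C@@H]1CC[C@]2(C)[C@H](CCC23OCCO3)C1(C)C | intermediate
10 | 3-TBSO-4,4,10-trimethyl-trans-hydrindan-9-one | CC(C)(C)[Si](C)(C)O[C@@H]1CC[C@]2(C)[C@H](CCC2=O)C1(C)C | intermediate
11 | (Z)-9(8)-ethylidene hydrindane, C12 cis to C10 | CC(C)(C)[Si](C)(C)O[C@@H]1CC[C@]2(C)[C@H](CC/C2=C/C)C1(C)C | intermediate
12 | 8,9-diol, 9-OH on the open face, 8R | CC(C)(C)[Si](C)(C)O[C@@H]1CC[C@]2(C)[C@H](CC[C@@]2(O)[C@@H](C)O)C1(C)C | intermediate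
13 | C9 acetyl carbinol, 9-OH on the open face, acetyl on the methyl face | CC(C)(C)[Si](C)(C)O[C@@H]1CC[C@]2(C)[C@H](CC[C@@]2(O)C(C)=O)C1(C)C | intermediate
14 | di-tert-butoxyaluminium chelate of 13 (not isolated) | CC(C)(C)[Si](C)(C)O[C@@H]1CC[C@]2(C)[C@H](CC[C@@]2(O[Al](OC(C)(C)C)OC(C)(C)C)C(C)=O)C1(C)C | intermediate
15 | di-tert-butoxyaluminium alkoxide of 16 (not isolated) | CC(C)(C)[Si](C)(C)O[C@@H]1CC[C@]2(C)[C@H](CC[C@](C)(O[Al](OC(C)(C)C)OC(C)(C)C)C2=O)C1(C)C | intermediate
16 | ent-3β-(tert-butyldimethylsilyloxy)-8α-hydroxy-11-nordriman-9-one | CC(C)(C)[Si](C)(C)O[C@@H]1CC[C@]2(C)[C@H](CC[C@](C)(O)C2=O)C1(C)C | intermediate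
17 | 8-O-TES ether of 16 | CC(C)(C)[Si](C)(C)O[C@@H]1CC[C@]2(C)[C@H](CC[C@](C)(O[Si](CC)(CC)CC)C2=O)C1(C)C | intermediate
18 | ent-3β-TBSO-8α-TESO-drim-9(11)-ene | CC(C)(C)[Si](C)(C)O[C@@H]1CC[C@]2(C)[C@H](CC[C@](C)(O[Si](CC)(CC)CC)C2=C)C1(C)C | intermediate
19 | C11 primary alkylborane (not isolated) | CC(C)(C)[Si](C)(C)O[C@@H]1CC[C@]2(C)[C@H](CC[C@](C)(O[Si](CC)(CC)CC)[C@H]2CB)C1(C)C | intermediate
20 | ent-3β-TBSO-8α-TESO-driman-11-ol, H-9 on the open face | CC(C)(C)[Si](C)(C)O[C@@H]1CC[C@]2(C)[C@H](CC[C@](C)(O[Si](CC)(CC)CC)[C@H]2CO)C1(C)C | intermediate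
21 | 7-[(ent-3β-TBSO-8α-TESO-driman-11-yl)oxy]coumarin | CC(C)(C)[Si](C)(C)O[C@@H]1CC[C@]2(C)[C@H](CC[C@](C)(O[Si](CC)(CC)CC)[C@H]2COc2ccc3ccc(=O)oc3c2)C1(C)C | intermediate
22 | 7-[(ent-3β,8α-dihydroxydriman-11-yl)oxy]coumarin | O[C@@H]1CC[C@]2(C)[C@H](CC[C@](C)(O)[C@H]2COc2ccc3ccc(=O)oc3c2)C1(C)C | intermediate
23 | angelic 2,4,6-trichlorobenzoic anhydride (not isolated) | C/C=C(/C)C(=O)OC(=O)c1c(Cl)cc(Cl)cc1Cl | intermediate
24 | CNP0189964.2, 3-O-angelate of 22 (3R,5S,8S,9R,10R) | C/C=C(/C)C(=O)O[C@@H]1CC[C@]2(C)[C@H](CC[C@](C)(O)[C@H]2COc2ccc3ccc(=O)oc3c2)C1(C)C | target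

**Total step count:** 16. **Longest linear sequence:** 16 steps (1 → 24).

**Steps most likely to fail**

*Step 12.* The titanium methylidene may fail to reach a carbonyl flanked by two fully substituted carbons, and long heating may cause slow loss of the silyl ether. The fallback is a two-stage addition–elimination that sets out from 17. Me3SiCH2Li with CeCl3 in THF (−78 → 0 °C) should add from the open face to give the β-hydroxysilane F1. KH in THF then brings about the syn Peterson elimination, which involves no cation and can only give the exocyclic alkene. The route is rejoined at 18.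

*Step 10.* C10 may migrate in competition with C7, and reversible shifts on longer heating may erode the C8 configuration. The fallback runs the same C7–C8 bond formation and the same five-to-six enlargement one oxidation level lower and irreversibly, setting out from 12.
- MsCl and Et3N should sulfonylate only the secondary hydroxyl to give the C8 mesylate F2.
- Et3Al in CH2Cl2 (−78 → 0 °C) then triggers a semipinacol shift, as known for steroid 17-hydroxy-20-sulfonates. C7 displaces the mesylate with inversion and gives the 8-deoxy ketone ent-3β-TBSO-11-nordriman-9-one F3.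
- C8 is the only enolisable position of F3. KN(SiMe3)2 followed by 2-(phenylsulfonyl)-3-phenyloxaziridine should put oxygen on the open face of the enolate, anti to the C10 methyl.
- The route is rejoined at 16.

*Step 5.* The alkene lies between two quaternary carbons, so hydrogen uptake may not occur, or poor facial selectivity on the metal surface may erode the trans fusion. The fallback replaces surface chemisorption by radical hydrogen-atom transfer and sets out from 8. With Mn(dpm)3 (cat.), PhSiH3 and tBuOOH in iPrOH at rt, a hydrogen atom adds to C6. The tertiary C5 radical is then quenched from the open face, anti to the axial C4 and C10 methyl groups. The route is rejoined at 9, and this path makes no new compound (F0).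

**Further compounds**
F1 | step 12 | 9-hydroxy-9-(trimethylsilylmethyl) adduct of 17, CH2SiMe3 on the open face | CC(C)(C)[Si](C)(C)O[C@@H]1CC[C@]2(C)[C@H](CC[C@](C)(O[Si](CC)(CC)CC)[C@]2(O)C[Si](C)(C)C)C1(C)C
F2 | step 10 | C8 mesylate of diol 12 | CC(C)(C)[Si](C)(C)O[C@@H]1CC[C@]2(C)[C@H](CC[C@@]2(O)[C@@H](C)OS(C)(=O)=O)C1(C)C
F3 | step 10 | ent-3β-TBSO-11-nordriman-9-one, C8 methyl axial as formed by inversion | CC(C)(C)[Si](C)(C)O[C@@H]1CC[C@]2(C)[C@H](CC[C@@H](C)C2=O)C1(C)C
F0 | step 5 | none | none
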